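**Plan**
1. Retrosynthetic cuts, in order: the chalcone Cα=Cβ bond (Claisen–Schmidt), the bond from ring A (the central benzene ring) to the acyl carbon (aryllithium plus Weinreb amide), and the styryl C=C bond (cross-metathesis, back to a vinyl group).
2. Enabling feature: the six carbons of ring A then carry in sequence OH, CH(vinyl)(4-arylbutyl), OH, H, OCH3, H. The three oxygens form a 1,3,5 array, and the only carbon substituent lies between two of them and para to the methoxy group. A cyclobutenone and an ynol ether give this pattern on benzannulation.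
3. Ring A is cut into 3-methoxycyclobut-2-enone (four ring carbons, the methoxy oxygen, one phenol oxygen) and a triisopropylsilyl ynol ether (the chain-bearing carbon and the adjacent C–O carbon). The bonds made run from the carbonyl carbon to the chain-bearing alkyne carbon and from cyclobutenone C2 to the oxygenated alkyne carbon.
4. Forward order: a 4-arylbutyl Grignard reagent and a silylated enyne chloride give the skipped enyne, whose terminal alkyne is oxidised to the ynol silyl ether. Ring A, the only ring built, is annulated onto it. The acetyl group, styryl arm and chalcone arm follow in that order before one global deprotection. Rings B, C and D (the three 4-hydroxyphenyl rings) are bought.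
5. Stereochemistry: the single (R) centre comes from a copper/phosphoramidite-catalysed enantioselective SN2' alkylation and is only carried afterwards. Both E alkenes arise under thermodynamic control (metathesis, aldol dehydration).

Key step: step 10

Assumption: the ligand antipode that gives the (R) product in step 5 is fixed by a test run, with the configuration checked on the desilylated enyne; nothing else in the route depends on which antipode that is.

Step 1
Reactants: 1 4-bromophenol
Product: 2 1-bromo-4-(methoxymethoxy)benzene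
Conditions: MOMCl (1.3 equiv), iPr2NEt (1.5 equiv), CH2Cl2, 0 °C to rt
Reagents that add atoms: chloromethyl methyl ether (MOMCl), COCCl
Why: O-alkylation of a phenol with an α-chloro ether (MOM protection) is routine, and the acetal tolerates the Grignard, organolithium, fluoride, thermal and hydroxide steps that follow.

Step 2
Reactants: 2 1-bromo-4-(methoxymethoxy)benzene; 3 1,4-dibromobutane
Product: 5 1-(4-bromobutyl)-4-(methoxymethoxy)benzene, via arylmagnesium bromide 4 (not isolated)
Conditions: Mg, THF, reflux; then added to 3 (3 equiv), Li2CuCl4 (3 mol %), THF, 0 °C to rt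
Reagents that add atoms: none
Why: Kochi-type copper-catalysed coupling of an aryl Grignard reagent with a primary alkyl bromide is well established, and the excess of dibromide should hold the reaction at monosubstitution.

Step 3
Reactants: 6 (E)-pent-2-en-4-yn-1-ol
Product: 8 (E)-5-(trimethylsilyl)pent-2-en-4-yn-1-ol, via bis-silylated enynol 7 (not isolated)
Conditions: n-BuLi (2.1 equiv), THF, −78 °C; TMSCl (2.2 equiv), −78 °C to rt; then 1 M HCl, rt
Reagents that add atoms: chlorotrimethylsilane, C[Si](C)(C)Cl
Why: Double deprotonation and silylation followed by selective hydrolysis of the far more labile O–Si bond is the standard C-silylation of an alkynol and leaves the E alkene untouched.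

Step 4
Reactants: 8 (E)-5-(trimethylsilyl)pent-2-en-4-yn-1-ol
Product: 9 (E)-(5-chloropent-3-en-1-yn-1-yl)trimethylsilane
Conditions: NCS (1.2 equiv), Me2S (1.3 equiv), CH2Cl2, −20 to 0 °C
Reagents that add atoms: N-chlorosuccinimide, O=C1CCC(=O)N1Cl
Why: Corey–Kim chlorination converts primary allylic alcohols into the chlorides by SN2 collapse of an alkoxysulfonium chloride, without allylic transposition or loss of alkene geometry.

Step 5
Reactants: 5 1-(4-bromobutyl)-4-(methoxymethoxy)benzene; 9 (E)-(5-chloropent-3-en-1-yn-1-yl)trimethylsilane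
Product: 11 (R)-{3-ethenyl-7-[4-(methoxymethoxy)phenyl]hept-1-yn-1-yl}trimethylsilane, via alkylmagnesium bromide 10 (not isolated)
Conditions: 5, Mg, Et2O, reflux; then slow addition to 9, monovalent copper thiophene-2-carboxylate Cu(O2C-C4H3S) (5 mol %), BINOL-derived phosphoramidite bearing a bis[1-(2-methoxyphenyl)ethyl]amino group (5.5 mol %, antipode giving R), CH2Cl2, −78 °C
Reagents that add atoms: none
Why: Copper-catalysed enantioselective allylic alkylation (SN2') of an enyne chloride with a primary alkyl Grignard reagent is a known route to skipped enynes: the chiral phosphoramidite–copper species selects one alkene face at the carbon next to the alkyne and so sets the (R) centre, while the silyl cap disfavours attack at the alkyne terminus.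

Step 6
Reactants: 11 (R)-{3-ethenyl-7-[4-(methoxymethoxy)phenyl]hept-1-yn-1-yl}trimethylsilane
Product: 12 (R)-3-ethenyl-7-[4-(methoxymethoxy)phenyl]hept-1-yne
Conditions: K2CO3 (0.2 equiv), MeOH, 0 °C to rt
Reagents that add atoms: none
Why: Methoxide-catalysed protodesilylation of an alkynylsilane is fast under conditions too mild to move the skipped enyne into conjugation, so the stereocentre should hold.

Step 7
Reactants: 12 (R)-3-ethenyl-7-[4-(methoxymethoxy)phenyl]hept-1-yne
Product: 15 (R)-({3-ethenyl-7-[4-(methoxymethoxy)phenyl]hept-1-yn-1-yl}oxy)triisopropylsilane, via lithium acetylide 13 (not isolated), via lithium ynolate 14 (not isolated)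
Conditions: n-BuLi (1.0 equiv), THF, −78 °C; LiOOt-Bu [t-BuOOH + LiHMDS, 1.1 equiv each, THF, −78 °C], −78 to 0 °C; TIPSOTf (1.3 equiv), −78 to 0 °C
Reagents that add atoms: tert-butyl hydroperoxide, CC(C)(C)OO; triisopropylsilyl trifluoromethanesulfonate, CC(C)[Si](C(C)C)(C(C)C)OS(=O)(=O)C(F)(F)F
Why: Oxygenation of a lithium acetylide by lithium tert-butyl peroxide to the ynolate, then O-silylation with a bulky silyl triflate, is the standard preparation of triisopropylsilyl ynol ethers, and one equivalent of base removes only the sp C–H, so the propargylic, allylic hydrogen stays in place.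

Step 8
Reactants: 16 ethoxyacetylene; 17 acetone
Product: 19 3-ethoxycyclobut-2-en-1-one, via ketene 18 (not isolated)
Conditions: 17 pyrolysed in a hot-wire ketene generator (ca. 700 °C), gas stream passed into 16 (solution in hexanes), CH2Cl2, 0 °C to rt
Reagents that add atoms: none
Why: The ketene–alkyne [2+2] cycloaddition is known for this very pair, and the unsubstituted carbon of the ynol ether bonds to the ketene carbonyl carbon to give the 3-alkoxy isomer.

Step 9
Reactants: 19 3-ethoxycyclobut-2-en-1-one
Product: 20 3-methoxycyclobut-2-en-1-one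
Conditions: MeOH (solvent), camphorsulfonic acid (2 mol %), rt; Et3N quench, distillation under reduced pressure
Reagents that add atoms: methanol, CO
Why: Acid-catalysed transetherification of a vinylogous ester (addition–elimination at C3) follows the path by which aqueous acid hydrolyses this enol ether, and the large excess of methanol should drive the exchange.

Step 10
Reactants: 15 (R)-({3-ethenyl-7-[4-(methoxymethoxy)phenyl]hept-1-yn-1-yl}oxy)triisopropylsilane; 20 3-methoxycyclobut-2-en-1-one
Product: 25 (R)-5-methoxy-2-{7-[4-(methoxymethoxy)phenyl]hept-1-en-3-yl}-3-[(triisopropylsilyl)oxy]phenol, via vinylketene 21 (not isolated), via vinylcyclobutenone 22 (not isolated), via dienylketene 23 (not isolated), via cyclohexadienone 24 (not isolated)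
Conditions: 20 (1.2 equiv, added in portions), toluene, sealed tube, argon, 120 °C, then 145 °C
Reagents that add atoms: none
Why: Heat opens 20 by a four-electron electrocyclic reaction (C1–C4 cleaved) to (1-methoxyvinyl)ketene 21, which adds 15 across its C=C=O unit in a [2+2] cycloaddition to give the 4-(1-methoxyvinyl)cyclobutenone 22; a second four-electron opening gives dienylketene 23, which cyclises to dienone 24 and enolises to phenol 25. This is the Danheiser benzannulation of a cyclobutenone with a siloxyalkyne, which gives resorcinol monosilyl ethers and has carried ynol ethers with a branched, stereodefined propargylic carbon; the 3-alkoxy group on the four-membered ring is the less common feature and, as part of a vinylogous ester, should require the upper end of the usual temperature range. Ring A closes by a six-electron electrocyclisation joining the ketene carbonyl carbon to the terminal CH2 of 23, and since only the isomer with ketene and methoxyvinyl groups cis on the central double bond can close, the reversible opening of 22 should funnel the material through it. No new stereocentre survives, because C4 of 22 is flattened on opening, and the (R) centre never joins the reacting π system and meets neither acid nor base. The step needs one orientation in the [2+2] event, which the oxygen lone pair secures by making the chain-bearing alkyne carbon the nucleophile toward the ketene carbonyl carbon, so the chain ends up between the new OH and the OTIPS group and para to OCH3. The unactivated vinyl group and the MOM ether are spectators beside the much more ketenophilic ynol ether, a silyl ynol ether has no retro-ene path to a ketene, and portionwise addition of 20 limits ketene self-reaction and acylation of the product phenol.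

Step 11
Reactants: 25 (R)-5-methoxy-2-{7-[4-(methoxymethoxy)phenyl]hept-1-en-3-yl}-3-[(triisopropylsilyl)oxy]phenol
Product: 26 (R)-5-methoxy-2-{7-[4-(methoxymethoxy)phenyl]hept-1-en-3-yl}benzene-1,3-diol
Conditions: TBAF (1.2 equiv), AcOH (1.2 equiv), THF, 0 °C
Reagents that add atoms: none
Why: Fluoride-driven cleavage of an aryl silyl ether is fast at 0 °C, and the acetic acid buffer keeps the electron-rich resorcinol protonated and leaves the MOM ether and alkene untouched.

Step 12
Reactants: 26 (R)-5-methoxy-2-{7-[4-(methoxymethoxy)phenyl]hept-1-en-3-yl}benzene-1,3-diol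
Product: 27 (R)-5-methoxy-1,3-bis(methoxymethoxy)-2-{7-[4-(methoxymethoxy)phenyl]hept-1-en-3-yl}benzene
Conditions: NaH (2.5 equiv), MOMCl (2.5 equiv), DMF, 0 °C to rt
Reagents that add atoms: chloromethyl methyl ether (MOMCl), COCCl
Why: Williamson-type O-alkylation of both phenoxides gives ring A two identical acetals, which make its two free positions equivalent, later chelate the aryllithium and survive hydroxide.

Step 13
Reactants: 27 (R)-5-methoxy-1,3-bis(methoxymethoxy)-2-{7-[4-(methoxymethoxy)phenyl]hept-1-en-3-yl}benzene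
Product: 28 (R)-2-bromo-1-methoxy-3,5-bis(methoxymethoxy)-4-{7-[4-(methoxymethoxy)phenyl]hept-1-en-3-yl}benzene
Conditions: NBS (1.0 equiv), MeCN, −20 °C, dark
Reagents that add atoms: N-bromosuccinimide, O=C1CCC(=O)N1Br
Why: In this electrophilic aromatic bromination all three alkoxy groups of ring A direct to its two equivalent free positions, so ring A should far outpace the mono-oxygenated ring and the vinyl group, and one equivalent at low temperature should stop at the monobromide.

Step 14
Reactants: 28 (R)-2-bromo-1-methoxy-3,5-bis(methoxymethoxy)-4-{7-[4-(methoxymethoxy)phenyl]hept-1-en-3-yl}benzene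
Product: 31 (R)-1-[6-methoxy-2,4-bis(methoxymethoxy)-3-{7-[4-(methoxymethoxy)phenyl]hept-1-en-3-yl}phenyl]ethan-1-one, via aryllithium 29 (not isolated), via tetrahedral lithium adduct 30 (not isolated)
Conditions: n-BuLi (1.05 equiv), THF, −78 °C; MeC(O)N(OMe)Me (1.5 equiv), −78 to 0 °C; then H2O
Reagents that add atoms: N-methoxy-N-methylacetamide, CC(=O)N(C)OC
Why: Bromine–lithium exchange at −78 °C is faster than deprotonation of the benzylic, allylic C–H, the flanking OMe and OMOM oxygens stabilise the aryllithium, and the Weinreb ketone synthesis rests at the chelated adduct until water releases the methyl ketone.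

Step 15
Reactants: 31 (R)-1-[6-methoxy-2,4-bis(methoxymethoxy)-3-{7-[4-(methoxymethoxy)phenyl]hept-1-en-3-yl}phenyl]ethan-1-one; 32 4-acetoxystyrene
Product: 33 4-[(1E,3R)-3-[3-acetyl-4-methoxy-2,6-bis(methoxymethoxy)phenyl]-7-[4-(methoxymethoxy)phenyl]hept-1-en-1-yl]phenyl acetate
Conditions: 32 (3 equiv), second-generation Hoveyda–Grubbs catalyst RuCl2(H2IMes)(=CH-C6H4-2-OiPr) (5 mol %), 1,4-benzoquinone (10 mol %), CH2Cl2, 40 °C, argon sparge
Reagents that add atoms: none
Why: Olefin cross-metathesis between an allylically branched terminal alkene that homodimerises slowly and an excess of a readily exchanging styrene should give the E-styrene with loss of ethene, and benzoquinone intercepts ruthenium hydrides that could move the double bond toward the stereocentre.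

Step 16
Reactants: 33 4-[(1E,3R)-3-[3-acetyl-4-methoxy-2,6-bis(methoxymethoxy)phenyl]-7-[4-(methoxymethoxy)phenyl]hept-1-en-1-yl]phenyl acetate; 34 4-(methoxymethoxy)benzaldehyde
Product: 37 (E)-1-[3-{(1E,3R)-1-(4-hydroxyphenyl)-7-[4-(methoxymethoxy)phenyl]hept-1-en-3-yl}-6-methoxy-2,4-bis(methoxymethoxy)phenyl]-3-[4-(methoxymethoxy)phenyl]prop-2-en-1-one, via phenolic ketone 35 (not isolated), via aldol adduct 36 (not isolated)
Conditions: 34 (1.5 equiv), KOH (10 equiv), MeOH, rt to 40 °C; then AcOH to pH 6
Reagents that add atoms: none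
Why: In this Claisen–Schmidt condensation hydroxide first cleaves the aryl acetate, then the methyl ketone enolate adds to the non-enolisable aldehyde and E1cB loss of water gives the E-enone, as established for 3'-alkyl-6'-methoxy-2',4'-bis(methoxymethoxy)acetophenones, while the phenoxide on the styryl ring lowers the acidity of the adjacent C–H and so protects the stereocentre.

Step 17
Reactants: 37 (E)-1-[3-{(1E,3R)-1-(4-hydroxyphenyl)-7-[4-(methoxymethoxy)phenyl]hept-1-en-3-yl}-6-methoxy-2,4-bis(methoxymethoxy)phenyl]-3-[4-(methoxymethoxy)phenyl]prop-2-en-1-one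
Product: 38 (E)-1-[3-{(1E,3R)-1,7-bis(4-hydroxyphenyl)hept-1-en-3-yl}-2,4-dihydroxy-6-methoxyphenyl]-3-(4-hydroxyphenyl)prop-2-en-1-one
Conditions: 3 M aq. HCl–MeOH (1:4), argon, rt, stopped at full conversion
Reagents that add atoms: none
Why: Acid-catalysed acetal exchange with methanol removes all four MOM groups under conditions proven on 3'-prenylated 2',4'-dihydroxy-6'-methoxychalcones, whose trisubstituted alkene is at least as acid-sensitive as the styrene here, and it affects neither the aryl methyl ether nor the stereocentre.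

**Compound list**
1 | 4-bromophenol | Oc1ccc(Br)cc1 | starting material
2 | 1-bromo-4-(methoxymethoxy)benzene | COCOc1ccc(Br)cc1 | intermediate
3 | 1,4-dibromobutane | BrCCCCBr | starting material
4 | 4-(methoxymethoxy)phenylmagnesium bromide (formed in situ) | COCOc1ccc([Mg]Br)cc1 | intermediate
5 | 1-(4-bromobutyl)-4-(methoxymethoxy)benzene | COCOc1ccc(CCCCBr)cc1 | intermediate
6 | (E)-pent-2-en-4-yn-1-ol | C#C/C=C/CO | starting material
7 | (E)-trimethyl{5-[(trimethylsilyl)oxy]pent-3-en-1-yn-1-yl}silane (formed in situ) | C[Si](C)(C)C#C/C=C/CO[Si](C)(C)C | intermediate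
8 | (E)-5-(trimethylsilyl)pent-2-en-4-yn-1-ol | C[Si](C)(C)C#C/C=C/CO | intermediate
9 | (E)-(5-chloropent-3-en-1-yn-1-yl)trimethylsilane | C[Si](C)(C)C#C/C=C/CCl | intermediate
10 | 4-[4-(methoxymethoxy)phenyl]butylmagnesium bromide (formed in situ) | COCOc1ccc(CCCC[Mg]Br)cc1 | intermediate
11 | (R)-{3-ethenyl-7-[4-(methoxymethoxy)phenyl]hept-1-yn-1-yl}trimethylsilane | C[Si](C)(C)C#C[C@@H](C=C)CCCCc1ccc(OCOC)cc1 | intermediate
12 | (R)-3-ethenyl-7-[4-(methoxymethoxy)phenyl]hept-1-yne | C#C[C@@H](C=C)CCCCc1ccc(OCOC)cc1 | intermediate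
13 | lithium acetylide of 12, (R) (formed in situ) | [Li]C#C[C@@H](C=C)CCCCc1ccc(OCOC)cc1 | intermediate
14 | lithium ynolate derived from 13, (R) (formed in situ) | [Li]OC#C[C@@H](C=C)CCCCc1ccc(OCOC)cc1 | intermediate
15 | (R)-({3-ethenyl-7-[4-(methoxymethoxy)phenyl]hept-1-yn-1-yl}oxy)triisopropylsilane | CC(C)[Si](C(C)C)(C(C)C)OC#C[C@@H](C=C)CCCCc1ccc(OCOC)cc1 | intermediate
16 | ethoxyacetylene | CCOC#C | starting material
17 | acetone | CC(C)=O | starting material
18 | ketene (generated and consumed directly) | C=C=O | intermediate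
19 | 3-ethoxycyclobut-2-en-1-one | CCOC1=CC(=O)C1 | intermediate
20 | 3-methoxycyclobut-2-en-1-one | COC1=CC(=O)C1 | intermediate
21 | (1-methoxyvinyl)ketene, 3-methoxybuta-1,3-dien-1-one (formed in situ) | C=C(OC)C=C=O | intermediate
22 | 4-(1-methoxyvinyl)-3-[(triisopropylsilyl)oxy]cyclobut-2-en-1-one bearing the (R) side chain at C2, either configuration at C4 (formed in situ) | O=C1C([C@@H](C=C)CCCCc2ccc(OCOC)cc2)=C(O[Si](C(C)C)(C(C)C)C(C)C)C1C(=C)OC | intermediate
23 | dienylketene with ketene and methoxyvinyl groups cis on the central double bond, (R) side chain on the ketene carbon (formed in situ) | O=C=C([C@@H](C=C)CCCCc1ccc(OCOC)cc1)/C(O[Si](C(C)C)(C(C)C)C(C)C)=C\C(=C)OC | intermediate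
24 | 5-methoxy-3-[(triisopropylsilyl)oxy]cyclohexa-2,4-dien-1-one bearing the (R) side chain at C2 (formed in situ) | O=C1CC(OC)=CC(O[Si](C(C)C)(C(C)C)C(C)C)=C1[C@@H](C=C)CCCCc2ccc(OCOC)cc2 | intermediate
25 | (R)-5-methoxy-2-{7-[4-(methoxymethoxy)phenyl]hept-1-en-3-yl}-3-[(triisopropylsilyl)oxy]phenol | COc1cc(O)c([C@@H](C=C)CCCCc2ccc(OCOC)cc2)c(O[Si](C(C)C)(C(C)C)C(C)C)c1 | intermediate
26 | (R)-5-methoxy-2-{7-[4-(methoxymethoxy)phenyl]hept-1-en-3-yl}benzene-1,3-diol | COc1cc(O)c([C@@H](C=C)CCCCc2ccc(OCOC)cc2)c(O)c1 | intermediate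
27 | (R)-5-methoxy-1,3-bis(methoxymethoxy)-2-{7-[4-(methoxymethoxy)phenyl]hept-1-en-3-yl}benzene | COc1cc(OCOC)c([C@@H](C=C)CCCCc2ccc(OCOC)cc2)c(OCOC)c1 | intermediate
28 | (R)-2-bromo-1-methoxy-3,5-bis(methoxymethoxy)-4-{7-[4-(methoxymethoxy)phenyl]hept-1-en-3-yl}benzene | COc1cc(OCOC)c([C@@H](C=C)CCCCc2ccc(OCOC)cc2)c(OCOC)c1Br | intermediate
29 | aryllithium from 28, (R) (formed in situ) | COc1cc(OCOC)c([C@@H](C=C)CCCCc2ccc(OCOC)cc2)c(OCOC)c1[Li] | intermediate
30 | lithium alkoxide adduct of 29 to N-methoxy-N-methylacetamide, (R) at the side chain (formed in situ) | COc1cc(OCOC)c([C@@H](C=C)CCCCc2ccc(OCOC)cc2)c(OCOC)c1C(C)(O[Li])N(C)OC | intermediate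
31 | (R)-1-[6-methoxy-2,4-bis(methoxymethoxy)-3-{7-[4-(methoxymethoxy)phenyl]hept-1-en-3-yl}phenyl]ethan-1-one | COc1cc(OCOC)c([C@@H](C=C)CCCCc2ccc(OCOC)cc2)c(OCOC)c1C(C)=O | intermediate
32 | 4-acetoxystyrene | CC(=O)Oc1ccc(C=C)cc1 | starting material
33 | 4-[(1E,3R)-3-[3-acetyl-4-methoxy-2,6-bis(methoxymethoxy)phenyl]-7-[4-(methoxymethoxy)phenyl]hept-1-en-1-yl]phenyl acetate | COc1cc(OCOC)c([C@@H](/C=C/c2ccc(OC(C)=O)cc2)CCCCc2ccc(OCOC)cc2)c(OCOC)c1C(C)=O | intermediate
34 | 4-(methoxymethoxy)benzaldehyde | COCOc1ccc(C=O)cc1 | starting material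
35 | 1-[3-{(1E,3R)-1-(4-hydroxyphenyl)-7-[4-(methoxymethoxy)phenyl]hept-1-en-3-yl}-6-methoxy-2,4-bis(methoxymethoxy)phenyl]ethan-1-one (formed in situ) | COc1cc(OCOC)c([C@@H](/C=C/c2ccc(O)cc2)CCCCc2ccc(OCOC)cc2)c(OCOC)c1C(C)=O | intermediate
36 | β-hydroxy ketone from 35 and 34, (R) at the side chain, either configuration at the carbinol (formed in situ) | COc1cc(OCOC)c([C@@H](/C=C/c2ccc(O)cc2)CCCCc2ccc(OCOC)cc2)c(OCOC)c1C(=O)CC(O)c1ccc(OCOC)cc1 | intermediate
37 | (E)-1-[3-{(1E,3R)-1-(4-hydroxyphenyl)-7-[4-(methoxymethoxy)phenyl]hept-1-en-3-yl}-6-methoxy-2,4-bis(methoxymethoxy)phenyl]-3-[4-(methoxymethoxy)phenyl]prop-2-en-1-one | COc1cc(OCOC)c([C@@H](/C=C/c2ccc(O)cc2)CCCCc2ccc(OCOC)cc2)c(OCOC)c1C(=O)/C=C/c1ccc(OCOC)cc1 | intermediate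
38 | (E)-1-[3-{(1E,3R)-1,7-bis(4-hydroxyphenyl)hept-1-en-3-yl}-2,4-dihydroxy-6-methoxyphenyl]-3-(4-hydroxyphenyl)prop-2-en-1-one | COc1cc(O)c([C@@H](/C=C/c2ccc(O)cc2)CCCCc2ccc(O)cc2)c(O)c1C(=O)/C=C/c1ccc(O)cc1 | target

**Step count.** Total: 17 steps. Longest linear sequence: 13 steps (steps 1, 2, 5, 6, 7 and 10 to 17, from 1).

**Steps most likely to fail**

Step 10. The donor-stabilised enone of 20 may open so slowly that, at the temperature then needed, silyl migration within 15 or self-reaction of the ketene takes over.
- Fallback: the same vinylketene 21 is generated at room temperature from an open-chain diazo ketone by photochemical Wolff rearrangement, the diazo ketone variant of the same annulation.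
- Commercial 3,3-dimethoxybutan-2-one is distilled from catalytic p-TsOH to give 3-methoxybut-3-en-2-one F1.
- LiHMDS and 2,2,2-trifluoroethyl trifluoroacetate (THF, −78 °C) give 1,1,1-trifluoro-5-methoxyhex-5-ene-2,4-dione F2.
- Mesyl azide, Et3N and water in MeCN (detrifluoroacetylative diazo transfer) give 1-diazo-3-methoxybut-3-en-2-one F3.
- The fallback sets out from 15. Irradiation of F3 with 15 (254 nm, CH2Cl2, rt), then warming to 80–110 °C, passes through 21 to 24 and comes back to the route at 25.

Step 5. Attack of the organocopper species at the chloride-bearing carbon or at the alkyne terminus, or weak facial discrimination next to the slim alkynyl group, may erode regio- and enantioselectivity.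
- Fallback: the polarity is reversed, so that the alkyne becomes the nucleophile and the arylbutyl chain sits in the allylic electrophile. The fallback sets out from 5.
- Dilithiated propargyl alcohol (n-BuLi, THF–DMPU) is alkylated with 5 to give 7-[4-(methoxymethoxy)phenyl]hept-2-yn-1-ol F4.
- Semihydrogenation (H2, Pd/CaCO3 poisoned with Pb(OAc)2, quinoline) gives (Z)-7-[4-(methoxymethoxy)phenyl]hept-2-en-1-ol F5.
- ClP(O)(OEt)2 and pyridine give diethyl (Z)-7-[4-(methoxymethoxy)phenyl]hept-2-en-1-yl phosphate F6.
- Copper–carbene catalysed enantioselective SN2' alkynylation with (triisopropylsilyl)acetylene (CuCl, chiral phenol-bearing imidazolinium salt, LiOt-Bu, CH2Cl2, rt) gives (R)-{3-ethenyl-7-[4-(methoxymethoxy)phenyl]hept-1-yn-1-yl}triisopropylsilane F7.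
- TBAF (THF, 0 °C) then comes back to the route at 12.

Step 17. While the hindered ring A acetals are slowly lost, the acid may protonate the electron-rich 4-hydroxystyryl double bond, after which a neighbouring phenol closes onto the benzylic position. The acid may also promote ring closure of the 2'-hydroxychalcone.
- Fallback: acid is applied before the styrene exists, and the last step becomes a fluoride desilylation. The fallback sets out from 31.
- Claisen–Schmidt condensation of 31 with 34 (KOH, MeOH) gives (E)-1-[6-methoxy-2,4-bis(methoxymethoxy)-3-{(3R)-7-[4-(methoxymethoxy)phenyl]hept-1-en-3-yl}phenyl]-3-[4-(methoxymethoxy)phenyl]prop-2-en-1-one F8.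
- HCl–MeOH, now facing only an unactivated vinyl group, gives (E)-1-[2,4-dihydroxy-3-{(3R)-7-(4-hydroxyphenyl)hept-1-en-3-yl}-6-methoxyphenyl]-3-(4-hydroxyphenyl)prop-2-en-1-one F9.
- Cross-metathesis with commercial 4-(tert-butyldimethylsilyloxy)styrene (second-generation Hoveyda–Grubbs catalyst, EtOAc, 40 °C) gives the styryl-ring tert-butyldimethylsilyl ether of the target, F10. Aryl exchange at the enone is harmless here, because it leads to the same phenol after desilylation.
- Et3N·3HF (THF, 0 °C) comes back to the route at 38.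

**Further compounds**
F1 | step 10 | 3-methoxybut-3-en-2-one | C=C(OC)C(C)=O
F2 | step 10 | 1,1,1-trifluoro-5-methoxyhex-5-ene-2,4-dione | C=C(OC)C(=O)CC(=O)C(F)(F)F
F3 | step 10 | 1-diazo-3-methoxybut-3-en-2-one | C=C(OC)C(=O)C=[N+]=[N-]
F4 | step 5 | 7-[4-(methoxymethoxy)phenyl]hept-2-yn-1-ol | OCC#CCCCCc1ccc(OCOC)cc1
F5 | step 5 | (Z)-7-[4-(methoxymethoxy)phenyl]hept-2-en-1-ol | OC/C=C\CCCCc1ccc(OCOC)cc1
F6 | step 5 | diethyl (Z)-7-[4-(methoxymethoxy)phenyl]hept-2-en-1-yl phosphate | CCOP(=O)(OCC)OC/C=C\CCCCc1ccc(OCOC)cc1
F7 | step 5 | (R)-{3-ethenyl-7-[4-(methoxymethoxy)phenyl]hept-1-yn-1-yl}triisopropylsilane | CC(C)[Si](C(C)C)(C(C)C)C#C[C@@H](C=C)CCCCc1ccc(OCOC)cc1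
F8 | step 17 | (E)-1-[6-methoxy-2,4-bis(methoxymethoxy)-3-{(3R)-7-[4-(methoxymethoxy)phenyl]hept-1-en-3-yl}phenyl]-3-[4-(methoxymethoxy)phenyl]prop-2-en-1-one | COc1cc(OCOC)c([C@@H](C=C)CCCCc2ccc(OCOC)cc2)c(OCOC)c1C(=O)/C=C/c1ccc(OCOC)cc1
F9 | step 17 | (E)-1-[2,4-dihydroxy-3-{(3R)-7-(4-hydroxyphenyl)hept-1-en-3-yl}-6-methoxyphenyl]-3-(4-hydroxyphenyl)prop-2-en-1-one | COc1cc(O)c([C@@H](C=C)CCCCc2ccc(O)cc2)c(O)c1C(=O)/C=C/c1ccc(O)cc1
F10 | step 17 | tert-butyldimethylsilyl ether of the target at the styryl ring, (R) | COc1cc(O)c([C@@H](/C=C/c2ccc(O[Si](C)(C)C(C)(C)C)cc2)CCCCc2ccc(O)cc2)c(O)c1C(=O)/C=C/c1ccc(O)cc1
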